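## Retrosynthetic overview

1. Target ⇐ chemoselective 5-O-demethylation of 3,5,6,7,8,4'-hexamethoxyflavone ⇐ O-methylation of the corresponding 3-hydroxyflavone (flavonol).
2. Flavonol ⇐ C3-oxygenation of tangeretin (5,6,7,8,4'-pentamethoxyflavone) by epoxidation and acid-catalysed ring opening.
3. Tangeretin ⇐ oxidative cyclisation of a 2'-hydroxychalcone; ring C is the only ring formed and is closed last, onto preformed aromatic rings A and B.
4. Chalcone ⇐ intermolecular Claisen–Schmidt aldol condensation of 2'-hydroxy-3',4',5',6'-tetramethoxyacetophenone with 4-methoxybenzaldehyde; this makes the key C–C bond, C2–C3 of the flavone.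
5. Acetophenone ⇐ 3,4,5-trimethoxyphenol by ortho-acetylation, ring bromination and copper-catalysed methoxylation.

Assumption: the target has no stereocentre (it is achiral), so there is no enantiomer to control. The only stereo-element set on the way is the E-alkene of the chalcone, and the racemic in-flask intermediates lose their stereocentres again.

## Route

Step 1
Reactants: 1 3,4,5-trimethoxyphenol
Product: 2 1-(6-hydroxy-2,3,4-trimethoxyphenyl)ethan-1-one
Conditions: AcOH (1.5 equiv) in BF3·OEt2, 90 °C, 2–3 h; then H2O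
Reagents that add atoms: acetic acid, CC(=O)O
Why: BF3-promoted Friedel–Crafts (Fries-type) C-acylation goes ortho to the phenol OH because the two ortho positions are equivalent and the para position is blocked, and the hydrogen-bonded o-hydroxyaryl ketone formed is deactivated toward a second acylation.

Step 2
Reactants: 2 1-(6-hydroxy-2,3,4-trimethoxyphenyl)ethan-1-one
Product: 3 1-(3-bromo-2-hydroxy-4,5,6-trimethoxyphenyl)ethan-1-one
Conditions: NBS (1.05 equiv), MeCN, 0 °C → rt, 2 h
Reagents that add atoms: N-bromosuccinimide, O=C1CCC(=O)N1Br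
Why: Electrophilic aromatic bromination at the single remaining ring C–H, which is ortho to OH and OMe, is far faster than α-bromination of the acetyl group under neutral NBS conditions.

Step 3
Reactants: 3 1-(3-bromo-2-hydroxy-4,5,6-trimethoxyphenyl)ethan-1-one
Product: 4 1-(2-hydroxy-3,4,5,6-tetramethoxyphenyl)ethan-1-one
Conditions: NaOMe (25% in MeOH, 8 equiv), CuBr (20 mol %), DMF, 110 °C, N2, 8 h; then 2 M HCl
Reagents that add atoms: NaOMe (sodium methoxide), [Na+].[O-]C
Why: Ullmann-type copper-catalysed methoxylation of an aryl bromide ortho to a phenoxide is the same transformation as the classical conversion of 5-bromovanillin into syringaldehyde, which tolerates a free phenol and a carbonyl group.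

Step 4
Reactants: 4 1-(2-hydroxy-3,4,5,6-tetramethoxyphenyl)ethan-1-one; 5 4-methoxybenzaldehyde
Product: 7 (E)-1-(2-hydroxy-3,4,5,6-tetramethoxyphenyl)-3-(4-methoxyphenyl)prop-2-en-1-one, via aldol adduct 6 (not isolated)
Conditions: 5 (1.2 equiv), KOH (50% aq.), EtOH, rt, 36 h; then 2 M HCl to pH 3
Reagents that add atoms: none
Why: In this Claisen–Schmidt (crossed aldol) condensation the methyl-ketone enolate of 4 adds to the non-enolisable aldehyde 5 and the aldol 6 dehydrates by E1cB to the conjugated, thermodynamically favoured E-enone, so no stereocentre survives.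

Step 5
Reactants: 7 (E)-1-(2-hydroxy-3,4,5,6-tetramethoxyphenyl)-3-(4-methoxyphenyl)prop-2-en-1-one
Product: 9 5,6,7,8-tetramethoxy-2-(4-methoxyphenyl)-4H-chromen-4-one (tangeretin), via flavanone 8 (not isolated)
Conditions: I2 (10 mol %), DMSO, 130 °C, 3 h; then aq. Na2S2O3
Reagents that add atoms: none
Why: Oxa-Michael ring closure to flavanone 8 followed by iodine-mediated dehydrogenation, with DMSO re-oxidising HI to I2, reliably turns 2'-hydroxychalcones carrying a 6'-OMe group into flavones, where the one-pot Algar–Flynn–Oyamada alternative tends to give aurones.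

Step 6
Reactants: 9 5,6,7,8-tetramethoxy-2-(4-methoxyphenyl)-4H-chromen-4-one
Product: 11 3-hydroxy-5,6,7,8-tetramethoxy-2-(4-methoxyphenyl)-4H-chromen-4-one, via 2,3-epoxyflavanone 10 (not isolated)
Conditions: DMDO (about 0.07 M in acetone, 3–4 equiv), CH2Cl2, 0 °C → rt, 16 h; evaporate; p-TsOH·H2O (10 mol %), CH2Cl2, rt, 1 h
Reagents that add atoms: dimethyldioxirane, CC1(C)OO1
Why: Neutral DMDO epoxidises the C2–C3 enol-ether double bond to the racemic cis-fused epoxide 10, which under acid catalysis opens to the C2 oxocarbenium ion and loses H-3 to give the aromatic flavonol, so the transient stereocentres are destroyed.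

Step 7
Reactants: 11 3-hydroxy-5,6,7,8-tetramethoxy-2-(4-methoxyphenyl)-4H-chromen-4-one
Product: 12 3,5,6,7,8-pentamethoxy-2-(4-methoxyphenyl)-4H-chromen-4-one
Conditions: MeI (3 equiv), K2CO3 (3 equiv), acetone, reflux, 6 h
Reagents that add atoms: iodomethane, CI
Why: Williamson O-methylation of the only free hydroxyl group in the molecule cannot give regioisomers.

Step 8
Reactants: 12 3,5,6,7,8-pentamethoxy-2-(4-methoxyphenyl)-4H-chromen-4-one
Product: 13 5-hydroxy-3,6,7,8-tetramethoxy-2-(4-methoxyphenyl)-4H-chromen-4-one (5-hydroxyauranetin)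
Conditions: conc. HCl–EtOH (1:3 v/v), reflux, 24–48 h, HPLC monitoring
Reagents that add atoms: none
Why: In this selective acid-mediated O-demethylation only the 5-OMe group peri to the protonated C4 carbonyl is activated as a vinylogous oxocarbenium-type methyl ether and its cleavage gives a strongly chelated 5-OH, whereas the 3-OMe and the other aryl methyl ethers are inert to HCl, as is seen with closely related polymethoxyflavones.

## Compound list

1 | 3,4,5-trimethoxyphenol | COc1cc(O)cc(OC)c1OC | starting material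
2 | 1-(6-hydroxy-2,3,4-trimethoxyphenyl)ethan-1-one | CC(=O)c1c(O)cc(OC)c(OC)c1OC | intermediate
3 | 1-(3-bromo-2-hydroxy-4,5,6-trimethoxyphenyl)ethan-1-one | CC(=O)c1c(O)c(Br)c(OC)c(OC)c1OC | intermediate
4 | 1-(2-hydroxy-3,4,5,6-tetramethoxyphenyl)ethan-1-one | CC(=O)c1c(O)c(OC)c(OC)c(OC)c1OC | intermediate
5 | 4-methoxybenzaldehyde | COc1ccc(C=O)cc1 | starting material
6 | 3-hydroxy-1-(2-hydroxy-3,4,5,6-tetramethoxyphenyl)-3-(4-methoxyphenyl)propan-1-one (racemic aldol adduct) | COc1ccc(C(O)CC(=O)c2c(O)c(OC)c(OC)c(OC)c2OC)cc1 | intermediate (not isolated)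
7 | (E)-1-(2-hydroxy-3,4,5,6-tetramethoxyphenyl)-3-(4-methoxyphenyl)prop-2-en-1-one | COc1ccc(/C=C/C(=O)c2c(O)c(OC)c(OC)c(OC)c2OC)cc1 | intermediate
8 | 5,6,7,8-tetramethoxy-2-(4-methoxyphenyl)chroman-4-one (racemic flavanone) | COc1ccc(C2CC(=O)c3c(OC)c(OC)c(OC)c(OC)c3O2)cc1 | intermediate (not isolated)
9 | 5,6,7,8-tetramethoxy-2-(4-methoxyphenyl)-4H-chromen-4-one (tangeretin) | COc1ccc(-c2cc(=O)c3c(OC)c(OC)c(OC)c(OC)c3o2)cc1 | intermediate
10 | 2,3-epoxy-5,6,7,8-tetramethoxy-2-(4-methoxyphenyl)chroman-4-one (racemic, cis-fused; one enantiomer drawn) | O=C1[C@@H]2O[C@]2(c2ccc(OC)cc2)Oc2c(OC)c(OC)c(OC)c(OC)c12 | intermediate (not isolated)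
11 | 3-hydroxy-5,6,7,8-tetramethoxy-2-(4-methoxyphenyl)-4H-chromen-4-one | COc1ccc(-c2oc3c(OC)c(OC)c(OC)c(OC)c3c(=O)c2O)cc1 | intermediate
12 | 3,5,6,7,8-pentamethoxy-2-(4-methoxyphenyl)-4H-chromen-4-one (3,5,6,7,8,4'-hexamethoxyflavone) | COc1ccc(-c2oc3c(OC)c(OC)c(OC)c(OC)c3c(=O)c2OC)cc1 | intermediate
13 | 5-hydroxy-3,6,7,8-tetramethoxy-2-(4-methoxyphenyl)-4H-chromen-4-one (5-hydroxyauranetin) | COc1ccc(-c2oc3c(OC)c(OC)c(OC)c(O)c3c(=O)c2OC)cc1 | target

## Step count and risks

Total step count: 8. Longest linear sequence: 8 steps (1 → 13); 4-methoxybenzaldehyde 5 enters at step 4.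

The three steps most likely to fail are steps 3, 6 and 8.

The first risk is step 3: the copper-catalysed methoxylation of a hindered, very electron-rich bromophenol may stall or give mainly hydrodebromination back to 2. The fallback sets out from 3 and brings in the oxygen through boron instead of by C–O coupling. Miyaura borylation (B2pin2, PdCl2(dppf), KOAc, dioxane, 90 °C) gives the pinacol boronate 1-[2-hydroxy-4,5,6-trimethoxy-3-(4,4,5,5-tetramethyl-1,3,2-dioxaborolan-2-yl)phenyl]ethan-1-one F1. Mild oxidation (NaBO3·4H2O, THF/H2O, rt) gives the catechol 1-(2,3-dihydroxy-4,5,6-trimethoxyphenyl)ethan-1-one F2. Methylation with one equivalent of MeI (K2CO3, DMF, rt) then takes the 3-OH selectively, because the 2-OH is hydrogen-bonded to the acetyl group, and the fallback comes back to the route at 4.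

The second risk is step 6: DMDO may react sluggishly with the enone-type double bond or over-oxidise the electron-rich rings. The fallback sets out from 9 and hydroxylates C3 by deprotonation instead of epoxidation. LiN(iPr)2 (THF, −78 °C) gives the 3-lithio derivative 3-lithio-5,6,7,8-tetramethoxy-2-(4-methoxyphenyl)-4H-chromen-4-one F3. B(OMe)3 traps it as dimethyl [5,6,7,8-tetramethoxy-2-(4-methoxyphenyl)-4-oxo-4H-chromen-3-yl]boronate F4. Oxidation in the same flask with H2O2/AcOH gives the flavonol, and the fallback comes back to the route at 11.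

The third risk is step 8: the acid may also remove the 3-O-methyl group or react incompletely. The fallback sets out from 11 and inverts the order of the last two operations. The flavonol 11 is demethylated at O-5 (conc. HCl–EtOH, reflux) while no 3-O-methyl group is present to be lost, giving 3,5-dihydroxy-6,7,8-trimethoxy-2-(4-methoxyphenyl)-4H-chromen-4-one F5. The 3-OH alone is then methylated (Me2SO4 1.05 equiv, K2CO3, acetone, rt), because the 5-OH is strongly hydrogen-bonded to the C4 carbonyl and much less reactive, and the fallback comes back to the route at 13.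

## Further compounds

F1 | step 3 | 1-[2-hydroxy-4,5,6-trimethoxy-3-(4,4,5,5-tetramethyl-1,3,2-dioxaborolan-2-yl)phenyl]ethan-1-one | CC(=O)c1c(O)c(B2OC(C)(C)C(C)(C)O2)c(OC)c(OC)c1OC
F2 | step 3 | 1-(2,3-dihydroxy-4,5,6-trimethoxyphenyl)ethan-1-one | CC(=O)c1c(O)c(O)c(OC)c(OC)c1OC
F3 | step 6 | 3-lithio-5,6,7,8-tetramethoxy-2-(4-methoxyphenyl)-4H-chromen-4-one | COc1ccc(-c2oc3c(OC)c(OC)c(OC)c(OC)c3c(=O)c2[Li])cc1
F4 | step 6 | dimethyl [5,6,7,8-tetramethoxy-2-(4-methoxyphenyl)-4-oxo-4H-chromen-3-yl]boronate | COc1ccc(-c2oc3c(OC)c(OC)c(OC)c(OC)c3c(=O)c2B(OC)OC)cc1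
F5 | step 8 | 3,5-dihydroxy-6,7,8-trimethoxy-2-(4-methoxyphenyl)-4H-chromen-4-one | COc1ccc(-c2oc3c(OC)c(OC)c(OC)c(O)c3c(=O)c2O)cc1
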